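## Analysis of the target

The target is a 2-arylbenzofuran. Rings A and B form the benzofuran, which carries a free phenol at C6 and an (E)-geranyl chain at C7. The aryl group on benzofuran C2 is a 2,3-dihydrobenzofuran (ring C the benzene, ring D the dihydrofuran; locants O1, C2, C3, C3a, C4–C7, C7a). It is bonded through C4 and carries a phenol at C6 and a 2-hydroxypropan-2-yl group at C2. The only stereocentre is ring D C2, of S configuration, so the problem is one of absolute configuration alone and is best solved from the chiral pool. The geranyl chain has two trisubstituted alkenes ortho to a phenol: acid can cyclise it to a chroman, the E geometry must be kept, and once it is in place no electrophilic oxidant can be used, which rules out a late asymmetric epoxidation or dihydroxylation to make ring D. The tertiary alcohol and the electron-rich benzofuran are further acid-sensitive sites. The hard part is ring C, a 1,2,3,5-tetrasubstituted benzene whose two carbon substituents (at C3a and C4) are adjacent and do not lie between the two oxygens, where resorcinol chemistry would put them. The strategy rests on the fact that rings C and D share the C3a–C7a bond and are bridged by O1–C2–C3. The open chain C4≡C3a–C3–C2–O1–C7a≡C7 is therefore a 1,6-diyne that already holds four carbons of ring C, the stereocentre and the benzofuran on C4; only C5 and C6 are missing.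

## Retrosynthetic reasoning

Target 28 is traced back to its bis-MOM ether 27 by cutting only the two acetal C–O bonds. A MOM group is chosen on the ring A phenol because it is also the directing group for the C7 metalation, and on the tertiary alcohol because it survives every basic and organometallic step.

Phenol 27 is traced back to arylboronate 26 by exchanging the C6–O bond for a C6–B bond. Boron is a masked phenol that can be unveiled under mild, non-acidic oxidation which leaves the alkenes alone.

Boronate 26 is cut at C3a–C7a, C4–C5 and C6–C7 into diyne 24 and ethynylboronate 25. This is the cut the whole route is built around: it removes rings C and D together, leaves the stereocentre on a tether where no bond to it is formed, and delivers C5 and C6 from a purchased two-carbon unit. The forward reaction has to couple the two tethered alkynes with each other rather than with themselves, take up 25 with boron next to C7, and run at room temperature, because 24 is a heat-sensitive secondary alkyl ethynyl ether.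

Ynol ether 24 is traced back through dichlorovinyl ether 21 to alcohol 20 by cutting the O–C(sp) bond. Building the ethynyl ether on the intact alcohol keeps the C2–O bond of the stereocentre untouched, so configuration cannot be lost.

Alcohol 20 is cut at the C3–C(alkyne) bond into alkyne 11 and epoxide 18. An acetylide opens a terminal epoxide at its CH2 carbon, which again leaves the stereocentre alone and joins the two halves convergently.

Epoxide 18 is traced back through diol 16, acetonide 15 and tertiary alcohol 14 to ester 12. The stereocentre of 12 becomes C2 of the target with retention throughout, and the ester carbon becomes the carbinol carbon bearing the two methyl groups.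

Alkyne 11 is traced back through silyl alkyne 10 to 6 and geranyl bromide 7 (C7–C bond), then to iodide 4 and silylacetylene 5 (C2–C bond), and through 2 to benzofuranol 1. The order matters: C2–H is the most acidic position of 2, so C2 is functionalised first and thereby blocked, and only then is C7 metalated between the MOM ether and the furan oxygen.

## Alternatives that were turned down

Alternative 1: Ring D is cut at O1–C2 and C2–C3 and made by a [4+1] annulation. An ortho-quinone methide, released by base from a sulfone, takes up a chiral ammonium ylide of a bromoacetate and closes to the dihydrobenzofuran ester A1, tert-butyl (2S)-4-bromo-6-[tri(propan-2-yl)silyloxy]-2,3-dihydro-1-benzofuran-2-carboxylate. In its favour, ring C is a purchased arene, so there is no orientation question in building it; the ester becomes the tertiary alcohol with a methyl Grignard reagent, and the bromide is a handle for a dependable Suzuki–Miyaura coupling. Against it, the methide carbon (future C3) is unsubstituted here, so all the enantiocontrol has to come from the ammonium-bearing carbon, which is acidic and can equilibrate before ring closure; the known high selectivities belong to methides that carry a substituent. The sulfone precursor also needs a regioselective functionalisation between a phenol and a bromine, and the geranylated benzofuran-2-yl boron partner still has to be made. On precedent for each bond-forming event, alternative 1 is stronger than the chosen route. The chosen route offers instead a stereocentre that is bought and never touched, and one operation that builds both rings.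

Alternative 2: Ring C is kept as an arene and cut at C4–benzofuran C2 and C3a–C3. A bis(silyloxy)aryne is attacked at C4 by a benzofuran-2-yl Grignard reagent, and the new arylmagnesium at C3a opens a chiral epoxide under copper catalysis to give the open-chain alcohol A2, (2R)-1-{2-[7-geranyl-6-(methoxymethoxy)-1-benzofuran-2-yl]-4,6-bis[tri(propan-2-yl)silyloxy]phenyl}-3-(methoxymethoxy)-3-methylbutan-2-ol. In its favour, it is a three-component coupling that assembles the whole carbon skeleton at once, and the silyloxy group next to the aryne should steer the nucleophile to C4. Against it, the arylmagnesium formed is flanked by two ortho substituents and must open an epoxide that is itself next to a quaternary carbon. No ring is closed, so ring D still has to be made by a Mitsunobu-type displacement with inversion at a neopentyl-like carbinol, where elimination competes and the configuration is put at risk. Both routes carry one ambitious step, but in alternative 2 the uncertain steps continue after it, whereas in the chosen route only protecting-group and oxidation chemistry follows the key step.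

Alternative 3: Ring B is cut at C2=C3. An aryl ester joins the two halves, and low-valent titanium from TiCl3 and zinc couples the aldehyde carbon with the ester carbonyl carbon to give the tris-silyl ether A3 of the target (tri(propan-2-yl)silyl on both phenols, triethylsilyl on the tertiary alcohol). In its favour, this ring closure is a known way to make 2-arylbenzofurans, the esterification that precedes it is reliable, and the final deprotection needs only fluoride, which suits the geranyl phenol better than acid. On those two points it is stronger than the chosen route. Against it, the key step makes the easy ring: the ring C/ring D acid with its stereocentre and the 3-geranyl-2,4-dioxygenated benzaldehyde each need a full synthesis with their own regiochemical problems, and a large excess of Lewis-acidic titanium and zinc salts at reflux must spare three silyl ethers. The chosen route is shorter and puts its one risk on the step that solves the hardest part of the structure.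

Key step: step 13

Assumption: compounds 1, 5, 7, 12 and 25 are taken as purchasable; geranyl = (2E)-3,7-dimethylocta-2,6-dien-1-yl, MOM = methoxymethyl, TIPS = tri(propan-2-yl)silyl, Bpin = 4,4,5,5-tetramethyl-1,3,2-dioxaborolan-2-yl.

## Route

Step 1
Reactants: 1 benzofuran-6-ol
Product: 2 6-(methoxymethoxy)-1-benzofuran
Conditions: MOMCl, iPr2NEt, CH2Cl2, 0 °C → rt
Reagents that add atoms: chloromethyl methyl ether (MOMCl), COCCl
Why: O-alkylation of the phenol (Williamson-type); the MOM acetal withstands all later bases and organometallics and is the directing group for step 4.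

Step 2
Reactants: 2 6-(methoxymethoxy)-1-benzofuran
Product: 4 2-iodo-6-(methoxymethoxy)-1-benzofuran, via 2-lithiobenzofuran 3 (not isolated)
Conditions: n-BuLi (1.05 equiv), THF, −78 °C; I2, −78 °C → rt
Reagents that add atoms: iodine, II
Why: Kinetic deprotonation of the heteroaryl C2–H, the most acidic C–H, at −78 °C, where alkoxy-directed lithiation of the benzo ring is still slow, followed by iodinolysis of the C–Li bond.

Step 3
Reactants: 4 2-iodo-6-(methoxymethoxy)-1-benzofuran; 5 ethynyltri(propan-2-yl)silane
Product: 6 {[6-(methoxymethoxy)-1-benzofuran-2-yl]ethynyl}tri(propan-2-yl)silane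
Conditions: PdCl2(PPh3)2 (2 mol %), CuI (4 mol %), Et3N, THF, rt
Reagents that add atoms: none
Why: Sonogashira coupling of a reactive heteroaryl iodide; the bulky silyl cap shields the alkyne from butyllithium in step 4 and blocks C2.

Step 4
Reactants: 6 {[6-(methoxymethoxy)-1-benzofuran-2-yl]ethynyl}tri(propan-2-yl)silane; 7 geranyl bromide
Product: 10 {[7-geranyl-6-(methoxymethoxy)-1-benzofuran-2-yl]ethynyl}tri(propan-2-yl)silane, via aryllithium 8 (not isolated), via arylcopper 9 (not isolated)
Conditions: n-BuLi (1.1 equiv), THF, −78 → −10 °C; CuBr·SMe2 (1.1 equiv), −78 °C; 7 (1.2 equiv), −78 °C → rt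
Reagents that add atoms: none
Why: Directed ortho-metalation at C7, the only C–H flanked by the MOM ether and the furan oxygen now that C2 is blocked; transmetalation to copper makes the allylic substitution occur at the primary carbon of 7 with the E alkene retained.

Step 5
Reactants: 10 {[7-geranyl-6-(methoxymethoxy)-1-benzofuran-2-yl]ethynyl}tri(propan-2-yl)silane
Product: 11 2-ethynyl-7-geranyl-6-(methoxymethoxy)-1-benzofuran
Conditions: TBAF, THF, 0 °C → rt
Reagents that add atoms: none
Why: Fluoride-induced cleavage of the C(sp)–Si bond; alkenes and the MOM acetal are inert to fluoride.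

Step 6
Reactants: 12 methyl (4S)-2,2-dimethyl-1,3-dioxolane-4-carboxylate
Product: 14 2-[(4S)-2,2-dimethyl-1,3-dioxolan-4-yl]propan-2-ol, via methyl ketone 13 (not isolated)
Conditions: MeMgBr (3 equiv), THF, 0 °C → rt; aq NH4Cl
Reagents that add atoms: methylmagnesium bromide, C[Mg]Br
Why: Double Grignard addition to the ester through ketone 13; the stereocentre is not a reacting centre, and excess reagent at low temperature makes addition to 13 outrun enolisation towards it.

Step 7
Reactants: 14 2-[(4S)-2,2-dimethyl-1,3-dioxolan-4-yl]propan-2-ol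
Product: 15 (4S)-4-[2-(methoxymethoxy)propan-2-yl]-2,2-dimethyl-1,3-dioxolane
Conditions: MOMCl, iPr2NEt, Bu4NI (cat.), CH2Cl2, 40 °C
Reagents that add atoms: chloromethyl methyl ether (MOMCl), COCCl
Why: O-alkylation of the tertiary alcohol by the reactive iodomethyl ether formed in situ; the alcohol must be masked before the epoxide and the ynol ether are made.

Step 8
Reactants: 15 (4S)-4-[2-(methoxymethoxy)propan-2-yl]-2,2-dimethyl-1,3-dioxolane
Product: 16 (2S)-3-(methoxymethoxy)-3-methylbutane-1,2-diol
Conditions: AcOH/H2O (4:1), 40 °C
Reagents that add atoms: none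
Why: Hydrolysis of the terminal acetonide under weak acid, which cleaves the strained ketal far faster than the acyclic MOM acetal.

Step 9
Reactants: 16 (2S)-3-(methoxymethoxy)-3-methylbutane-1,2-diol
Product: 18 (2S)-2-[2-(methoxymethoxy)propan-2-yl]oxirane, via primary tosylate 17 (not isolated)
Conditions: NaH (2.2 equiv), N-tosylimidazole (1.05 equiv), THF, 0 °C → rt
Reagents that add atoms: none
Why: Selective sulfonylation of the unhindered primary hydroxyl and intramolecular Williamson closure by the secondary alkoxide; the C–O bond at the stereocentre is kept, so the S configuration is retained.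

Step 10
Reactants: 11 2-ethynyl-7-geranyl-6-(methoxymethoxy)-1-benzofuran; 18 (2S)-2-[2-(methoxymethoxy)propan-2-yl]oxirane
Product: 20 (4S)-1-[7-geranyl-6-(methoxymethoxy)-1-benzofuran-2-yl]-5-(methoxymethoxy)-5-methylhex-1-yn-4-ol, via lithium acetylide 19 (not isolated)
Conditions: 11 (1.3 equiv), n-BuLi, THF, −78 °C; BF3·OEt2, −78 °C; 18, −78 °C; H2O
Reagents that add atoms: none
Why: BF3-promoted opening of a terminal epoxide by a lithium acetylide at the unhindered CH2 carbon (SN2); no bond to the stereocentre is made or broken, so the alcohol is (4S).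

Step 11
Reactants: 20 (4S)-1-[7-geranyl-6-(methoxymethoxy)-1-benzofuran-2-yl]-5-(methoxymethoxy)-5-methylhex-1-yn-4-ol
Product: 21 2-[(4S)-4-{[(E)-1,2-dichloroethenyl]oxy}-5-(methoxymethoxy)-5-methylhex-1-yn-1-yl]-7-geranyl-6-(methoxymethoxy)-1-benzofuran
Conditions: KH (1.3 equiv), THF, 0 °C; Cl2C=CHCl (1.2 equiv), −50 °C → rt
Reagents that add atoms: trichloroethylene, ClC=C(Cl)Cl
Why: The alkoxide of 20 adds to dichloroacetylene generated in situ from trichloroethylene and the vinyl anion is protonated anti, which should give the (E)-dichlorovinyl ether; the O–C bond at the stereocentre is untouched.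

Step 12
Reactants: 21 2-[(4S)-4-{[(E)-1,2-dichloroethenyl]oxy}-5-(methoxymethoxy)-5-methylhex-1-yn-1-yl]-7-geranyl-6-(methoxymethoxy)-1-benzofuran
Product: 24 2-[(4S)-4-(ethynyloxy)-5-(methoxymethoxy)-5-methylhex-1-yn-1-yl]-7-geranyl-6-(methoxymethoxy)-1-benzofuran, via chloroethynyl ether 22 (not isolated), via lithium alkoxyacetylide 23 (not isolated)
Conditions: n-BuLi (2.4 equiv), THF, −78 → −40 °C; MeOH, −78 °C; cold work-up, base-washed alumina, used at once
Reagents that add atoms: none
Why: Dehydrochlorination to chloroalkyne 22, chlorine–lithium exchange to 23 and protonation, the standard route to terminal ynol ethers; 24 is a heat- and acid-sensitive secondary alkyl ethynyl ether and is therefore not stored.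

Step 13
Reactants: 24 2-[(4S)-4-(ethynyloxy)-5-(methoxymethoxy)-5-methylhex-1-yn-1-yl]-7-geranyl-6-(methoxymethoxy)-1-benzofuran; 25 2-ethynyl-4,4,5,5-tetramethyl-1,3,2-dioxaborolane
Product: 26 2-{(2S)-4-[7-geranyl-6-(methoxymethoxy)-1-benzofuran-2-yl]-2-[2-(methoxymethoxy)propan-2-yl]-2,3-dihydro-1-benzofuran-6-yl}-4,4,5,5-tetramethyl-1,3,2-dioxaborolane
Conditions: Cp*RuCl(cod) (10 mol %), 25 (4 equiv), ClCH2CH2Cl, rt; 24 added slowly over 2 h
Reagents that add atoms: none
Why: Proposed new method: oxidative cyclisation of the two tethered alkynes of 24 on the Cp*RuCl fragment should form C3a–C7a and give a ruthenacycle fused to a five-membered cyclic ether, which is ring D, closed intramolecularly through the O1–C2–C3 tether in the way usual for a 1,6-diyne. Coordination and insertion of 25 followed by reductive elimination should then form C4–C5 and C6–C7, so that ring C closes as the six-membered arene by a two-bond annulation onto the metallacycle. The closest known reaction types are the [2+2+2] cyclotrimerisation of ynamide-tethered 1,6-diynes with alkynes to give indolines and the transition-metal-catalysed cyclotrimerisation of 1,6-diynes with alkynylboronates to give arylboronates; an O-alkyl ynol ether has not been shown as the tethered partner, which is why the step is a proposal. No stereocentre is formed: C2 lies on the tether, none of its bonds is made or broken, and its S configuration comes unchanged from 18. The step needs cross-selectivity, which slow addition of 24 to an excess of 25 should secure, because the diyne cyclises on the metal faster than two molecules of 25 couple. It needs the 1,3-orientation of the benzofuranyl and boryl groups: Cp*RuCl catalysts are the family expected to place the substituent of a terminal alkyne meta to the substituent of the diyne terminus, the boryl group turning away from the crowded carbon that carries the benzofuran, so that the boron-bearing carbon bonds to C7 and the CH carbon to C4. Room temperature is required because the ethynyl ether of 24 loses ketene by a retro-ene reaction on heating; this catalyst turns over at ambient temperature, which is the reason for preferring it to RhCl(PPh3)3, which often needs heating and gives a less dependable orientation with hetero-tethered diynes. The trisubstituted geranyl alkenes bind the metal far less well than alkynes, the MOM acetals are inert, and boron arrives as a masked phenol so that no second alkoxyalkyne is needed.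

Step 14
Reactants: 26 2-{(2S)-4-[7-geranyl-6-(methoxymethoxy)-1-benzofuran-2-yl]-2-[2-(methoxymethoxy)propan-2-yl]-2,3-dihydro-1-benzofuran-6-yl}-4,4,5,5-tetramethyl-1,3,2-dioxaborolane
Product: 27 (2S)-4-[7-geranyl-6-(methoxymethoxy)-1-benzofuran-2-yl]-2-[2-(methoxymethoxy)propan-2-yl]-2,3-dihydro-1-benzofuran-6-ol
Conditions: NaBO3·4H2O (3 equiv), THF/H2O (1:1), rt
Reagents that add atoms: sodium perborate (NaBO3), [Na+].[O-]OB=O
Why: Oxidation of the aryl C–B bond by 1,2-migration of the aryl group from boron to peroxide oxygen, which fixes the oxygen at C6; perborate is nucleophilic and mildly basic and should leave the alkenes, the benzofuran and the acetals alone.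

Step 15
Reactants: 27 (2S)-4-[7-geranyl-6-(methoxymethoxy)-1-benzofuran-2-yl]-2-[2-(methoxymethoxy)propan-2-yl]-2,3-dihydro-1-benzofuran-6-ol
Product: 28 (2S)-4-[7-geranyl-6-hydroxy-1-benzofuran-2-yl]-2-(2-hydroxypropan-2-yl)-2,3-dihydro-1-benzofuran-6-ol
Conditions: HCl (1.25 M in MeOH), THF, 40 °C
Reagents that add atoms: none
Why: Acid-catalysed acetal exchange with methanol removes both MOM groups; dilute acid at mild temperature is chosen so that the geranyl alkenes and the tertiary alcohol should survive, and the stereocentre is not involved.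

## Compound list

1 | benzofuran-6-ol | Oc1ccc2ccoc2c1 | starting material
2 | 6-(methoxymethoxy)-1-benzofuran | COCOc1ccc2ccoc2c1 | intermediate
3 | 2-lithio-6-(methoxymethoxy)-1-benzofuran | [Li]c1cc2ccc(OCOC)cc2o1 | intermediate
4 | 2-iodo-6-(methoxymethoxy)-1-benzofuran | COCOc1ccc2cc(I)oc2c1 | intermediate
5 | ethynyltri(propan-2-yl)silane | C#C[Si](C(C)C)(C(C)C)C(C)C | starting material
6 | {[6-(methoxymethoxy)-1-benzofuran-2-yl]ethynyl}tri(propan-2-yl)silane | COCOc1ccc2cc(C#C[Si](C(C)C)(C(C)C)C(C)C)oc2c1 | intermediate
7 | geranyl bromide, (2E)-1-bromo-3,7-dimethylocta-2,6-diene | CC(C)=CCC/C(C)=C/CBr | starting material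
8 | 7-lithio derivative of 6 | COCOc1ccc2cc(C#C[Si](C(C)C)(C(C)C)C(C)C)oc2c1[Li] | intermediate
9 | 7-cuprio derivative of 6 (arylcopper) | COCOc1ccc2cc(C#C[Si](C(C)C)(C(C)C)C(C)C)oc2c1[Cu] | intermediate
10 | {[7-geranyl-6-(methoxymethoxy)-1-benzofuran-2-yl]ethynyl}tri(propan-2-yl)silane | CC(C)=CCC/C(C)=C/Cc1c(OCOC)ccc2cc(C#C[Si](C(C)C)(C(C)C)C(C)C)oc12 | intermediate
11 | 2-ethynyl-7-geranyl-6-(methoxymethoxy)-1-benzofuran | CC(C)=CCC/C(C)=C/Cc1c(OCOC)ccc2cc(C#C)oc12 | intermediate
12 | methyl (4S)-2,2-dimethyl-1,3-dioxolane-4-carboxylate | COC(=O)[C@@H]1COC(C)(C)O1 | starting material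
13 | 1-[(4S)-2,2-dimethyl-1,3-dioxolan-4-yl]ethan-1-one | CC(=O)[C@@H]1COC(C)(C)O1 | intermediate
14 | 2-[(4S)-2,2-dimethyl-1,3-dioxolan-4-yl]propan-2-ol | CC(C)(O)[C@@H]1COC(C)(C)O1 | intermediate
15 | (4S)-4-[2-(methoxymethoxy)propan-2-yl]-2,2-dimethyl-1,3-dioxolane | COCOC(C)(C)[C@@H]1COC(C)(C)O1 | intermediate
16 | (2S)-3-(methoxymethoxy)-3-methylbutane-1,2-diol | COCOC(C)(C)[C@@H](O)CO | intermediate
17 | (2S)-2-hydroxy-3-(methoxymethoxy)-3-methylbutyl 4-methylbenzenesulfonate | COCOC(C)(C)[C@@H](O)COS(=O)(=O)c1ccc(C)cc1 | intermediate
18 | (2S)-2-[2-(methoxymethoxy)propan-2-yl]oxirane | COCOC(C)(C)[C@@H]1CO1 | intermediate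
19 | lithium acetylide of 11 | CC(C)=CCC/C(C)=C/Cc1c(OCOC)ccc2cc(C#C[Li])oc12 | intermediate
20 | (4S)-1-[7-geranyl-6-(methoxymethoxy)-1-benzofuran-2-yl]-5-(methoxymethoxy)-5-methylhex-1-yn-4-ol | CC(C)=CCC/C(C)=C/Cc1c(OCOC)ccc2cc(C#CC[C@@H](C(C)(C)OCOC)O)oc12 | intermediate
21 | 2-[(4S)-4-{[(E)-1,2-dichloroethenyl]oxy}-5-(methoxymethoxy)-5-methylhex-1-yn-1-yl]-7-geranyl-6-(methoxymethoxy)-1-benzofuran | CC(C)=CCC/C(C)=C/Cc1c(OCOC)ccc2cc(C#CC[C@@H](C(C)(C)OCOC)O/C(Cl)=C\Cl)oc12 | intermediate
22 | 2-[(4S)-4-[(chloroethynyl)oxy]-5-(methoxymethoxy)-5-methylhex-1-yn-1-yl]-7-geranyl-6-(methoxymethoxy)-1-benzofuran | CC(C)=CCC/C(C)=C/Cc1c(OCOC)ccc2cc(C#CC[C@@H](C(C)(C)OCOC)OC#CCl)oc12 | intermediate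
23 | lithium acetylide of 24 (lithium alkoxyacetylide) | CC(C)=CCC/C(C)=C/Cc1c(OCOC)ccc2cc(C#CC[C@@H](C(C)(C)OCOC)OC#C[Li])oc12 | intermediate
24 | 2-[(4S)-4-(ethynyloxy)-5-(methoxymethoxy)-5-methylhex-1-yn-1-yl]-7-geranyl-6-(methoxymethoxy)-1-benzofuran | CC(C)=CCC/C(C)=C/Cc1c(OCOC)ccc2cc(C#CC[C@@H](C(C)(C)OCOC)OC#C)oc12 | intermediate
25 | 2-ethynyl-4,4,5,5-tetramethyl-1,3,2-dioxaborolane | C#CB1OC(C)(C)C(C)(C)O1 | starting material
26 | 2-{(2S)-4-[7-geranyl-6-(methoxymethoxy)-1-benzofuran-2-yl]-2-[2-(methoxymethoxy)propan-2-yl]-2,3-dihydro-1-benzofuran-6-yl}-4,4,5,5-tetramethyl-1,3,2-dioxaborolane | CC(C)=CCC/C(C)=C/Cc1c(OCOC)ccc2cc(-c3cc(B5OC(C)(C)C(C)(C)O5)cc4c3C[C@@H](C(C)(C)OCOC)O4)oc12 | intermediate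
27 | (2S)-4-[7-geranyl-6-(methoxymethoxy)-1-benzofuran-2-yl]-2-[2-(methoxymethoxy)propan-2-yl]-2,3-dihydro-1-benzofuran-6-ol | CC(C)=CCC/C(C)=C/Cc1c(OCOC)ccc2cc(-c3cc(O)cc4c3C[C@@H](C(C)(C)OCOC)O4)oc12 | intermediate
28 | (2S)-4-{7-[(2E)-3,7-dimethylocta-2,6-dien-1-yl]-6-hydroxy-1-benzofuran-2-yl}-2-(2-hydroxypropan-2-yl)-2,3-dihydro-1-benzofuran-6-ol | CC(C)=CCC/C(C)=C/Cc1c(O)ccc2cc(-c3cc(O)cc4c3C[C@@H](C(C)(C)O)O4)oc12 | target

## Step count and least certain steps

Total step count: 15. Longest linear sequence: 11 steps (1 to 28 through steps 1–5 and 10–15); the branch from 12 runs through 10 steps (6–9 and 10–15).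

Step 13 (key step, proposed method). Three things may go wrong. The polarised ynol ether may override the steric preference, so that 25 is taken up in the reverse orientation and boron ends up at C5. The ethynyl ether may be lost by retro-ene fragmentation or hydration before it cyclises, or it may tie up the catalyst as a vinylidene. The diyne may oligomerise with itself. A change of room-temperature catalyst ([Rh(cod)2]BF4 with BINAP) would be tried first. The fallback uses known chemistry only, abandons the ynol ether, sets out from 2 and 18 and returns at 27; it therefore also covers a failure of step 12.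

- Ring C is bought as 3,5-dibromophenol F1 and silylated (TIPSCl, imidazole) to (3,5-dibromophenoxy)tri(propan-2-yl)silane F2.
- LDA at −78 °C removes the proton between the two bromine atoms, which the bulky, non-directing silyl ether leaves as the most acidic. The aryllithium opens epoxide 18 at its CH2 carbon with BF3·OEt2 to give (2S)-1-{2,6-dibromo-4-[tri(propan-2-yl)silyloxy]phenyl}-3-(methoxymethoxy)-3-methylbutan-2-ol F3.
- Intramolecular palladium-catalysed C–O coupling (Pd(OAc)2, a bulky di-tert-butylbiarylphosphine, Cs2CO3, toluene, 70 °C) joins the secondary alcohol to one of the two equivalent C–Br bonds. This closes ring D to (2S)-4-bromo-2-[2-(methoxymethoxy)propan-2-yl]-6-[tri(propan-2-yl)silyloxy]-2,3-dihydro-1-benzofuran F4 with the stereocentre untouched.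
- Compound 2 is lithiated at C2 as in step 2 and quenched with 2-isopropoxy-4,4,5,5-tetramethyl-1,3,2-dioxaborolane to give 2-[6-(methoxymethoxy)-1-benzofuran-2-yl]-4,4,5,5-tetramethyl-1,3,2-dioxaborolane F5.
- Suzuki–Miyaura coupling of F4 with F5 (Pd(dppf)Cl2, K3PO4, dioxane/water) gives (2S)-2-[2-(methoxymethoxy)propan-2-yl]-4-[6-(methoxymethoxy)-1-benzofuran-2-yl]-6-[tri(propan-2-yl)silyloxy]-2,3-dihydro-1-benzofuran F6.
- Metalation at benzofuran C7 and copper-mediated coupling with 7, exactly as in step 4 (C2 now being arylated), gives the 7-geranyl compound (2S)-4-[7-geranyl-6-(methoxymethoxy)-1-benzofuran-2-yl]-2-[2-(methoxymethoxy)propan-2-yl]-6-[tri(propan-2-yl)silyloxy]-2,3-dihydro-1-benzofuran F7.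
- TBAF then removes the silyl group to give 27.

Step 11. The potassium alkoxide of 20 sits next to an aryl-conjugated alkyne; it may cyclise onto the triple bond or isomerise the propargylic position to an allene before it is trapped. The fallback avoids a free alkoxide, sets out from 20 and returns at 24 through 22 and 23. Alcohol 20 is formylated with acetic formic anhydride and pyridine to (4S)-1-[7-geranyl-6-(methoxymethoxy)-1-benzofuran-2-yl]-5-(methoxymethoxy)-5-methylhex-1-yn-4-yl formate F8. Wittig-type dichloromethylenation of the formate (PPh3, CCl4, THF, 60 °C) gives the 2,2-dichloroethenyl ether 2-[(4S)-4-[(2,2-dichloroethenyl)oxy]-5-(methoxymethoxy)-5-methylhex-1-yn-1-yl]-7-geranyl-6-(methoxymethoxy)-1-benzofuran F9. n-BuLi at −78 °C converts it through 22 and 23 into 24 after protonation.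

Step 4. The allylic coupling may proceed with allylic transposition (attack at the tertiary end of 7, giving the branched isomer), or 7 may be consumed by homocoupling after halogen–metal exchange. The fallback sets out from 6 through 8 and returns at 10. It changes the bond-forming event to a palladium-catalysed Negishi coupling: 8 is transmetalated with ZnCl2 to the arylzinc chloride {7-[2-(tri(propan-2-yl)silylethynyl)-6-(methoxymethoxy)-1-benzofuran-7-yl]}zinc chloride F10, which is coupled with 7 using Pd(PPh3)4 in THF. The π-geranylpalladium intermediate should couple at its less substituted end with the E geometry kept.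

Step 15. Before the less labile tertiary MOM ether is gone, the acid may cyclise the freed ring A phenol onto the neighbouring geranyl alkene (chroman formation) or add methanol to the alkenes. The fallback sets out from 27 and returns at 28 without protic acid. TESOTf with 2,2′-bipyridyl in CH2Cl2 at 0 °C, followed by water, converts the aryl MOM ether and the free phenol into silyl ethers and releases the tertiary alcohol. This gives the bis(triethylsilyl) ether (2S)-2-(2-hydroxypropan-2-yl)-4-[7-geranyl-6-(triethylsilyloxy)-1-benzofuran-2-yl]-6-(triethylsilyloxy)-2,3-dihydro-1-benzofuran F11. TBAF buffered with AcOH then gives 28.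

## Further compounds

F1 | step 13 | 3,5-dibromophenol | Oc1cc(Br)cc(Br)c1
F2 | step 13 | (3,5-dibromophenoxy)tri(propan-2-yl)silane | CC(C)[Si](Oc1cc(Br)cc(Br)c1)(C(C)C)C(C)C
F3 | step 13 | (2S)-1-{2,6-dibromo-4-[tri(propan-2-yl)silyloxy]phenyl}-3-(methoxymethoxy)-3-methylbutan-2-ol | COCOC(C)(C)[C@@H](O)Cc1c(Br)cc(O[Si](C(C)C)(C(C)C)C(C)C)cc1Br
F4 | step 13 | (2S)-4-bromo-2-[2-(methoxymethoxy)propan-2-yl]-6-[tri(propan-2-yl)silyloxy]-2,3-dihydro-1-benzofuran | COCOC(C)(C)[C@@H]1Cc2c(Br)cc(O[Si](C(C)C)(C(C)C)C(C)C)cc2O1
F5 | step 13 | 2-[6-(methoxymethoxy)-1-benzofuran-2-yl]-4,4,5,5-tetramethyl-1,3,2-dioxaborolane | COCOc1ccc2cc(B3OC(C)(C)C(C)(C)O3)oc2c1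
F6 | step 13 | (2S)-2-[2-(methoxymethoxy)propan-2-yl]-4-[6-(methoxymethoxy)-1-benzofuran-2-yl]-6-[tri(propan-2-yl)silyloxy]-2,3-dihydro-1-benzofuran | COCOc1ccc2cc(-c3cc(O[Si](C(C)C)(C(C)C)C(C)C)cc4c3C[C@@H](C(C)(C)OCOC)O4)oc2c1
F7 | step 13 | (2S)-4-[7-geranyl-6-(methoxymethoxy)-1-benzofuran-2-yl]-2-[2-(methoxymethoxy)propan-2-yl]-6-[tri(propan-2-yl)silyloxy]-2,3-dihydro-1-benzofuran | CC(C)=CCC/C(C)=C/Cc1c(OCOC)ccc2cc(-c3cc(O[Si](C(C)C)(C(C)C)C(C)C)cc4c3C[C@@H](C(C)(C)OCOC)O4)oc12
F8 | step 11 | (4S)-1-[7-geranyl-6-(methoxymethoxy)-1-benzofuran-2-yl]-5-(methoxymethoxy)-5-methylhex-1-yn-4-yl formate | CC(C)=CCC/C(C)=C/Cc1c(OCOC)ccc2cc(C#CC[C@@H](C(C)(C)OCOC)OC=O)oc12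
F9 | step 11 | 2-[(4S)-4-[(2,2-dichloroethenyl)oxy]-5-(methoxymethoxy)-5-methylhex-1-yn-1-yl]-7-geranyl-6-(methoxymethoxy)-1-benzofuran | CC(C)=CCC/C(C)=C/Cc1c(OCOC)ccc2cc(C#CC[C@@H](C(C)(C)OCOC)OC=C(Cl)Cl)oc12
F10 | step 4 | {6-(methoxymethoxy)-2-[(tri(propan-2-yl)silyl)ethynyl]-1-benzofuran-7-yl}zinc chloride | COCOc1ccc2cc(C#C[Si](C(C)C)(C(C)C)C(C)C)oc2c1[Zn]Cl
F11 | step 15 | (2S)-2-(2-hydroxypropan-2-yl)-4-[7-geranyl-6-(triethylsilyloxy)-1-benzofuran-2-yl]-6-(triethylsilyloxy)-2,3-dihydro-1-benzofuran | CC(C)=CCC/C(C)=C/Cc1c(O[Si](CC)(CC)CC)ccc2cc(-c3cc(O[Si](CC)(CC)CC)cc4c3C[C@@H](C(C)(C)O)O4)oc12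
A1 | alternative 1 | tert-butyl (2S)-4-bromo-6-[tri(propan-2-yl)silyloxy]-2,3-dihydro-1-benzofuran-2-carboxylate | Brc1cc(O[Si](C(C)C)(C(C)C)C(C)C)cc2c1C[C@@H](C(=O)OC(C)(C)C)O2
A2 | alternative 2 | (2R)-1-{2-[7-geranyl-6-(methoxymethoxy)-1-benzofuran-2-yl]-4,6-bis[tri(propan-2-yl)silyloxy]phenyl}-3-(methoxymethoxy)-3-methylbutan-2-ol | CC(C)=CCC/C(C)=C/Cc1c(OCOC)ccc2cc(-c3cc(O[Si](C(C)C)(C(C)C)C(C)C)cc(O[Si](C(C)C)(C(C)C)C(C)C)c3C[C@H](C(C)(C)OCOC)O)oc12
A3 | alternative 3 | tris-silyl ether of the target, (2S)-4-{7-geranyl-6-[tri(propan-2-yl)silyloxy]-1-benzofuran-2-yl}-6-[tri(propan-2-yl)silyloxy]-2-[2-(triethylsilyloxy)propan-2-yl]-2,3-dihydro-1-benzofuran | CC(C)=CCC/C(C)=C/Cc1c(O[Si](C(C)C)(C(C)C)C(C)C)ccc2cc(-c3cc(O[Si](C(C)C)(C(C)C)C(C)C)cc4c3C[C@@H](C(C)(C)O[Si](CC)(CC)CC)O4)oc12
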